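**Assumption:** the SMILES is read as (2S) at C2 and (E) at the side-chain alkene. The (S)-ligand in step 12 is assigned by analogy with (S)-BINAP giving (S)-3-arylcyclohexanones; if it delivers 2R, use the (R)-ligand. The route is a design from known reaction types and has not been run.

## Retrosynthetic overview
1. Target ⇐ global MOM removal from an (S)-flavanone whose C2 stereocentre comes from Rh-catalysed asymmetric 1,4-addition of a catechol-derived arylboronic acid to a 6-alkylchromone.
2. The chromone (pyranone ring, formed second, onto the pre-built A-ring) comes from a 2'-hydroxyacetophenone in which only the OH remote from the side chain is free, which fixes 6- over 8-substitution.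
3. That acetophenone comes from phloroglucinol carrying one TIPS and two MOM ethers, by two successive directed ortho-metalations: alkylation between the two OMOM groups, then acetylation next to the OTIPS.
4. The side chain is (E)-8-bromo-2,6-dimethyloct-6-en-2-ol, made from geranyl acetate by selective hydration of the distal alkene, so the E geometry is bought, not made.
5. Ring order: A-ring (bought) → chromone C-ring → B-ring attached at C2 with stereocontrol.

## Route

**Step 1**
Reactants: **1** geranyl acetate
Product: **2** (E)-7-hydroxy-3,7-dimethyloct-2-en-1-yl acetate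
Conditions: Hg(OAc)2, THF/H2O (1:1), rt; then 3 M NaOH, NaBH4, 0 °C
Reagents that add atoms: water, O
Why: Markovnikov oxymercuration–demercuration occurs at the electron-rich distal alkene because the 2,3-alkene is deactivated by the allylic acetate; the E alkene is untouched.

**Step 2**
Reactants: **2** (E)-7-hydroxy-3,7-dimethyloct-2-en-1-yl acetate
Product: **3** (E)-3,7-dimethyloct-2-ene-1,7-diol
Conditions: K2CO3, MeOH, rt
Reagents that add atoms: none
Why: Simple acetate methanolysis; nothing else in the molecule is base-sensitive.

**Step 3**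
Reactants: **3** (E)-3,7-dimethyloct-2-ene-1,7-diol
Product: **4** (E)-8-bromo-2,6-dimethyloct-6-en-2-ol (used fresh)
Conditions: NBS, Me2S, CH2Cl2, −20 → 0 °C
Reagents that add atoms: NBS, BrN1C(=O)CCC1=O
Why: Corey–Kim bromination activates only the primary allylic alcohol and displaces it by SN2 without allylic transposition; the tertiary alcohol does not react.

**Step 4**
Reactants: **5** phloroglucinol
Product: **6** 5-[(triisopropylsilyl)oxy]benzene-1,3-diol
Conditions: TIPSCl (1.0 equiv), imidazole, DMF, 0 °C → rt
Reagents that add atoms: TIPSCl, CC(C)[Si](Cl)(C(C)C)C(C)C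
Why: Statistical monosilylation (about 40–50% expected, over-silylated material separable) marks the one oxygen that will become the ring oxygen O1.

**Step 5**
Reactants: **6** 5-[(triisopropylsilyl)oxy]benzene-1,3-diol
Product: **7** [3,5-bis(methoxymethoxy)phenoxy]triisopropylsilane
Conditions: MOMCl (2.5 equiv), i-Pr2NEt, CH2Cl2, 0 °C → rt
Reagents that add atoms: MOMCl, COCCl
Why: Phenol alkylation under mild amine base installs two metalation-directing groups without disturbing the aryl silyl ether.

**Step 6**
Reactants: **7** [3,5-bis(methoxymethoxy)phenoxy]triisopropylsilane (2.2 equiv, excess recovered) and **4** (E)-8-bromo-2,6-dimethyloct-6-en-2-ol (1.0 equiv)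
Product: **8** (E)-8-{2,6-bis(methoxymethoxy)-4-[(triisopropylsilyl)oxy]phenyl}-2,6-dimethyloct-6-en-2-ol
Conditions: n-BuLi (2.1 equiv), THF, 0 °C; then **4**, −78 → 0 °C
Reagents that add atoms: none
Why: Directed ortho-metalation occurs between the two cooperating OMOM groups (OTIPS is bulky and non-directing); one equivalent of aryllithium deprotonates the tertiary OH and the second displaces the primary allylic bromide by SN2 with retention of E geometry.

**Step 7**
Reactants: **8** (E)-8-{2,6-bis(methoxymethoxy)-4-[(triisopropylsilyl)oxy]phenyl}-2,6-dimethyloct-6-en-2-ol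
Product: **9** 1-{3-[(2E)-7-hydroxy-3,7-dimethyloct-2-en-1-yl]-2,4-bis(methoxymethoxy)-6-[(triisopropylsilyl)oxy]phenyl}ethan-1-one
Conditions: s-BuLi (2.3 equiv), TMEDA, THF, −78 °C; then MeC(O)N(OMe)Me, −78 → −20 °C
Reagents that add atoms: N-methoxy-N-methylacetamide, CC(=O)N(C)OC
Why: After alkoxide formation, a second OMOM-directed ortho-metalation takes the only remaining (symmetry-equivalent) ring C–H, and the Weinreb amide stops cleanly at the ketone; keeping −78 °C avoids O→C silyl migration.

**Step 8**
Reactants: **9** the TIPS-protected acetophenone from step 7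
Product: **10** 1-{6-hydroxy-3-[(2E)-7-hydroxy-3,7-dimethyloct-2-en-1-yl]-2,4-bis(methoxymethoxy)phenyl}ethan-1-one
Conditions: TBAF, THF, 0 °C
Reagents that add atoms: none
Why: Fluoride cleaves the aryl silyl ether selectively and leaves the MOM ethers intact, so the only free phenol is the one remote from the side chain.

**Step 9**
Reactants: **10** the 2'-hydroxyacetophenone from step 8
Product: **11** 6-[(2E)-7-hydroxy-3,7-dimethyloct-2-en-1-yl]-5,7-bis(methoxymethoxy)-4H-chromen-4-one
Conditions: Me2NCH(OMe)2, PhMe, 90 °C; concentrate; then AcOH, 50 °C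
Reagents that add atoms: DMF dimethyl acetal, COC(OC)N(C)C (supplies C2 of the chromone)
Why: Enaminone formation at the methyl ketone followed by intramolecular addition–elimination of the single free phenol (loss of Me2NH) gives the chromone; because only that phenol can cyclise, the side chain is unambiguously at C6.

**Step 10**
Reactants: **12** 4-bromocatechol
Product: **13** 4-bromo-1,2-bis(methoxymethoxy)benzene
Conditions: MOMCl, i-Pr2NEt, CH2Cl2, 0 °C → rt
Reagents that add atoms: MOMCl, COCCl
Why: Standard phenol protection, chosen so all four phenols carry the same group for one final deprotection.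

**Step 11**
Reactants: **13** 4-bromo-1,2-bis(methoxymethoxy)benzene
Product: **14** [3,4-bis(methoxymethoxy)phenyl]boronic acid
Conditions: n-BuLi, THF, −78 °C; B(Oi-Pr)3; then aq NH4Cl
Reagents that add atoms: triisopropyl borate, CC(C)OB(OC(C)C)OC(C)C; water, O
Why: Br–Li exchange at −78 °C is faster than ortho-metalation, and the borate is hydrolysed at near-neutral pH so the MOM ethers survive.

**Step 12**
Reactants: **11** the 6-alkyl-5,7-bis(MOM) chromone and **14** [3,4-bis(methoxymethoxy)phenyl]boronic acid (3 equiv)
Product: **15** (2S)-2-[3,4-bis(methoxymethoxy)phenyl]-6-[(2E)-7-hydroxy-3,7-dimethyloct-2-en-1-yl]-5,7-bis(methoxymethoxy)chroman-4-one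
Conditions: [RhCl(C2H4)2]2 (1.5 mol %), (S)-MeO-F12-BIPHEP (3.3 mol %), aq KOH (10 mol %), toluene/H2O, 35 °C
Reagents that add atoms: none
Why: Hayashi–Miyaura Rh-catalysed asymmetric 1,4-addition of the aryl group to the chromone sets C2 as S under ligand control (electron-poor bisphosphine for the deactivated chromone); mild temperature and only catalytic base suppress retro-oxa-Michael opening, and the isolated alkene and tertiary alcohol are inert.

**Step 13**
Reactants: **15** the tetra-MOM (2S)-flavanone
Product: **16** prokinawan, (2S)-2-(3,4-dihydroxyphenyl)-5,7-dihydroxy-6-[(2E)-7-hydroxy-3,7-dimethyloct-2-en-1-yl]chroman-4-one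
Conditions: 3 M aq HCl/MeOH (1:5), 40 °C, stopped at full conversion
Reagents that add atoms: none
Why: Acid-catalysed acetal cleavage removes all four MOM groups (formaldehyde trapped by MeOH); these conditions are mild enough that the C2 stereocentre should not racemise and the trisubstituted alkene and tertiary alcohol should survive.

## Compound list
1 | geranyl acetate | CC(=O)OC/C=C(\C)CCC=C(C)C | starting material
2 | (E)-7-hydroxy-3,7-dimethyloct-2-en-1-yl acetate | CC(=O)OC/C=C(\C)CCCC(C)(C)O | intermediate
3 | (E)-3,7-dimethyloct-2-ene-1,7-diol | OC/C=C(\C)CCCC(C)(C)O | intermediate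
4 | (E)-8-bromo-2,6-dimethyloct-6-en-2-ol | BrC/C=C(\C)CCCC(C)(C)O | intermediate
5 | phloroglucinol | Oc1cc(O)cc(O)c1 | starting material
6 | 5-[(triisopropylsilyl)oxy]benzene-1,3-diol | CC(C)[Si](Oc1cc(O)cc(O)c1)(C(C)C)C(C)C | intermediate
7 | [3,5-bis(methoxymethoxy)phenoxy]triisopropylsilane | COCOc1cc(OCOC)cc(O[Si](C(C)C)(C(C)C)C(C)C)c1 | intermediate
8 | (E)-8-{2,6-bis(methoxymethoxy)-4-[(triisopropylsilyl)oxy]phenyl}-2,6-dimethyloct-6-en-2-ol | COCOc1cc(O[Si](C(C)C)(C(C)C)C(C)C)cc(OCOC)c1C/C=C(\C)CCCC(C)(C)O | intermediate
9 | 1-{3-[(2E)-7-hydroxy-3,7-dimethyloct-2-en-1-yl]-2,4-bis(methoxymethoxy)-6-[(triisopropylsilyl)oxy]phenyl}ethan-1-one | CC(=O)c1c(OCOC)c(C/C=C(\C)CCCC(C)(C)O)c(OCOC)cc1O[Si](C(C)C)(C(C)C)C(C)C | intermediate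
10 | 1-{6-hydroxy-3-[(2E)-7-hydroxy-3,7-dimethyloct-2-en-1-yl]-2,4-bis(methoxymethoxy)phenyl}ethan-1-one | CC(=O)c1c(OCOC)c(C/C=C(\C)CCCC(C)(C)O)c(OCOC)cc1O | intermediate
11 | 6-[(2E)-7-hydroxy-3,7-dimethyloct-2-en-1-yl]-5,7-bis(methoxymethoxy)-4H-chromen-4-one | O=c1ccoc2cc(OCOC)c(C/C=C(\C)CCCC(C)(C)O)c(OCOC)c12 | intermediate
12 | 4-bromocatechol | Oc1ccc(Br)cc1O | starting material
13 | 4-bromo-1,2-bis(methoxymethoxy)benzene | COCOc1ccc(Br)cc1OCOC | intermediate
14 | [3,4-bis(methoxymethoxy)phenyl]boronic acid | COCOc1ccc(B(O)O)cc1OCOC | intermediate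
15 | (2S)-2-[3,4-bis(methoxymethoxy)phenyl]-6-[(2E)-7-hydroxy-3,7-dimethyloct-2-en-1-yl]-5,7-bis(methoxymethoxy)chroman-4-one | C/C(=C\Cc1c(OCOC)cc2c(c1OCOC)C(=O)C[C@@H](c1ccc(OCOC)c(OCOC)c1)O2)CCCC(C)(C)O | intermediate
16 | prokinawan | C/C(=C\Cc1c(O)cc2c(c1O)C(=O)C[C@@H](c1ccc(O)c(O)c1)O2)CCCC(C)(C)O | target

## Summary
Total steps: 13.
Longest linear sequence: 9 steps (geranyl acetate → target: steps 1, 2, 3, 6, 7, 8, 9, 12, 13). The phloroglucinol branch is 8 steps to the target (steps 4, 5, 6, 7, 8, 9, 12, 13) and the boronic acid branch is 4 (steps 10, 11, 12, 13).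

Three steps most likely to fail, each with a fallback that changes the approach:
1. **Step 7 (second metalation/acetylation).** Risks are lateral deprotonation at the benzylic–allylic CH2, silyl migration and enolisation of the Weinreb amide. Fallback: avoid the second lithiation by desilylating **8** to the symmetric phenol, then Mg-mediated ortho-formylation (MgCl2, Et3N, paraformaldehyde), MeMgBr addition and benzylic oxidation to reach **10**.
2. **Step 12 (Rh asymmetric 1,4-addition).** Risks are low reactivity of the electron-rich 5,7-dialkoxychromone, ring opening to the chalcone, and insufficient ee or the wrong sense. Fallback: Claisen–Schmidt condensation of **10** with 3,4-bis(methoxymethoxy)benzaldehyde and NaOAc cyclisation to racemic **15** (regiochemistry still fixed by the single free OH), then preparative chiral-phase resolution. Alternatively, build the carbinol by asymmetric aldol and close the ring by Mitsunobu inversion.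
3. **Step 13 (global MOM removal).** Risks are solvolysis or elimination of the tertiary alcohol, acid cyclisation of the ortho-allyl phenol to a chroman, and partial racemisation. Fallback: change the protecting-group plan so the last step is fluoride-based: cleave the A-ring MOM ethers at the achiral chromone **11**, re-protect as TBS ethers, use the bis-TBS catechol boronic acid in the Rh step, and finish with buffered HF·pyridine.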